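**Retrosynthetic overview**

1. The C1 ketone is taken back to a C1 carbinol that serves as a stereochemical relay: its hydroxyl directs a syn hydrogenation of a C3=C4 alkene in ring B, which sets C3 and C4 (methyl and aryl cis). C2 is carried unchanged from the first C–C bond formation.
2. The C3 methyl comes from a C3 iodide (Negishi). The iodo-alkene ring B comes from an acyclic arene–yne by iodonium-triggered 6-endo-dig closure of the C4–C4a bond, the only ring-forming event of the route.
3. Enabling feature: the C7 methoxy group of ring A is para to C4a (the nucleophilic carbon), and the 4-methoxy group of ring C is para to the carbon bonded to C4, so the activated C3≡C4 alkyne is polarised with C4 as its electrophilic end.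
4. The arene–yne is assembled from three bought pieces: Marshall propargylation of veratraldehyde with (R)-but-3-yn-2-yl mesylate (C1–C2 bond, sets C1 and C2) and Sonogashira coupling with the benzyl ether of 5-bromo-2-methoxyphenol (ring C to C4).
5. Order of rings: rings A and C are bought; ring B is closed in step 6.

Key step: step 6

Remark: tetralone numbering is used for all cyclic intermediates (C1 carbonyl or carbinol carbon, C2 and C3 methyl-bearing carbons, C4 aryl-bearing carbon, C4a and C8a fusion carbons; ring A the dimethoxybenzo ring, ring B the new carbocycle, ring C the pendant aryl ring), and the target is assumed to be the more stable C2 epimer (both methyl groups pseudoequatorial, aryl pseudoaxial), so that the C2 configuration installed in step 3 is not at risk later.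

**Step 1**
Reactants: 1 5-bromo-2-methoxyphenol
Product: 2 2-(benzyloxy)-4-bromo-1-methoxybenzene
Conditions: BnBr, K2CO3, DMF, rt
Reagents that add atoms: benzyl bromide, BrCc1ccccc1
Why: Williamson O-alkylation of the phenoxide gives a benzyl ether that should survive every later step and leave by neutral hydrogenolysis at the end.

**Step 2**
Reactants: 3 (R)-but-3-yn-2-ol
Product: 4 (R)-but-3-yn-2-yl methanesulfonate
Conditions: MsCl, Et3N, CH2Cl2, -78 to 0 °C
Reagents that add atoms: methanesulfonyl chloride, CS(=O)(=O)Cl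
Why: O-sulfonylation does not touch the stereocentre and provides the leaving group for the Marshall propargylation.

**Step 3**
Reactants: 4 (R)-but-3-yn-2-yl methanesulfonate; 5 3,4-dimethoxybenzaldehyde (veratraldehyde)
Product: 7 (1S,2S)-1-(3,4-dimethoxyphenyl)-2-methylbut-3-yn-1-ol, via allenylindium reagent 6 (not isolated)
Conditions: Pd(dppf)Cl2 (5 mol%), InI (1.5 equiv), THF/HMPA 3:1, rt; aq. NH4Cl
Reagents that add atoms: none
Why: Marshall propargylation: zerovalent palladium displaces the mesylate anti (SN2′), the allenyl group passes to indium with retention and adds to the aldehyde through a cyclic SE2′ transition state, so that the configuration of 4 becomes C2 (S) and the anti mode of addition sets C1 (S); the minor syn isomer should be removable by chromatography.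

**Step 4**
Reactants: 7 (1S,2S)-1-(3,4-dimethoxyphenyl)-2-methylbut-3-yn-1-ol
Product: 8 [(1S,2S)-1-(3,4-dimethoxyphenyl)-2-methylbut-3-yn-1-yl]oxy-triisopropylsilane
Conditions: TIPSOTf, 2,6-lutidine, CH2Cl2, 0 °C to rt
Reagents that add atoms: triisopropylsilyl trifluoromethanesulfonate, CC(C)[Si](OS(=O)(=O)C(F)(F)F)(C(C)C)C(C)C
Why: standard silylation of a secondary alcohol; the bulky silyl ether is chosen so that the C1 oxygen cannot compete as a nucleophile in step 6.

**Step 5**
Reactants: 8 [(1S,2S)-1-(3,4-dimethoxyphenyl)-2-methylbut-3-yn-1-yl]oxy-triisopropylsilane; 2 2-(benzyloxy)-4-bromo-1-methoxybenzene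
Product: 9 (3S,4S)-1-[3-(benzyloxy)-4-methoxyphenyl]-4-(3,4-dimethoxyphenyl)-3-methyl-4-(triisopropylsilyloxy)but-1-yne
Conditions: Pd(PhCN)2Cl2 (3 mol%), P(t-Bu)3 (6 mol%), CuI (2 mol%), i-Pr2NH, dioxane, rt
Reagents that add atoms: none
Why: Sonogashira coupling of the terminal alkyne with the electron-rich aryl bromide, for which the P(t-Bu)3 system should work at room temperature; no stereocentre is involved.

**Step 6**
Reactants: 9 (3S,4S)-1-[3-(benzyloxy)-4-methoxyphenyl]-4-(3,4-dimethoxyphenyl)-3-methyl-4-(triisopropylsilyloxy)but-1-yne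
Product: 10 (1S,2R)-4-[3-(benzyloxy)-4-methoxyphenyl]-3-iodo-6,7-dimethoxy-2-methyl-1-(triisopropylsilyloxy)-1,2-dihydronaphthalene
Conditions: I2 (3 equiv), NaHCO3 (3 equiv), MeCN, 0 °C to rt
Reagents that add atoms: iodine, [I][I]
Why: I2 forms an iodirenium ion on the C3≡C4 alkyne that opens towards C4 because the 4-methoxy group of ring C stabilises positive charge there; C4a of ring A, para to the C7 methoxy group, attacks C4 anti to iodine, and NaHCO3 takes the proton from the Wheland intermediate to give the 3-iodo-1,2-dihydronaphthalene. The closest known reaction type is the iodonium-induced carbocyclisation (intramolecular iodoarylation) of arene-tethered alkynes to 3-iodo-1,2-dihydronaphthalenes. Ring B closes in the 6-endo-dig mode by formation of the C4–C4a bond. No new stereocentre is formed: C1 and C2 are untouched, and the step instead lays down the tetrasubstituted C3=C4 alkene with iodine at C3, which carries both the later methyl group and the cis hydrogenation. The step needs 6-endo over 5-exo closure (secured by the aryl-stabilised cationic character at C4), C-attack by ring A over O-attack by the C1 oxygen (secured by the bulky TIPS group and the electron-rich ring), and attack at C4a rather than at the ipso carbon C8a or the hindered carbon between side chain and methoxy group (secured by the para methoxy group at C7 and by the strain of a 5-endo spirocycle).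

**Step 7**
Reactants: 10 (1S,2R)-4-[3-(benzyloxy)-4-methoxyphenyl]-3-iodo-6,7-dimethoxy-2-methyl-1-(triisopropylsilyloxy)-1,2-dihydronaphthalene
Product: 11 (1S,2S)-4-[3-(benzyloxy)-4-methoxyphenyl]-6,7-dimethoxy-2,3-dimethyl-1-(triisopropylsilyloxy)-1,2-dihydronaphthalene
Conditions: MeZnCl (3 equiv), Pd(P(t-Bu)3)2 (5 mol%), THF, 50 °C
Reagents that add atoms: methylzinc chloride, C[Zn]Cl
Why: Negishi cross-coupling of the hindered alkenyl iodide with a methylzinc reagent should put the C3 methyl group in place without moving the alkene; the electron-rich bulky phosphine is chosen for the tetrasubstituted alkenyl halide.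

**Step 8**
Reactants: 11 (1S,2S)-4-[3-(benzyloxy)-4-methoxyphenyl]-6,7-dimethoxy-2,3-dimethyl-1-(triisopropylsilyloxy)-1,2-dihydronaphthalene
Product: 12 (1S,2S)-4-[3-(benzyloxy)-4-methoxyphenyl]-6,7-dimethoxy-2,3-dimethyl-1,2-dihydronaphthalen-1-ol
Conditions: TBAF, THF, 0 °C to rt
Reagents that add atoms: none
Why: fluoride-mediated desilylation under basic conditions, chosen because the product is an arene hydrate that would lose water to a naphthalene under acid.

**Step 9**
Reactants: 12 (1S,2S)-4-[3-(benzyloxy)-4-methoxyphenyl]-6,7-dimethoxy-2,3-dimethyl-1,2-dihydronaphthalen-1-ol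
Product: 13 (1S,2S,3R,4R)-4-[3-(benzyloxy)-4-methoxyphenyl]-6,7-dimethoxy-2,3-dimethyl-1,2,3,4-tetrahydronaphthalen-1-ol
Conditions: [Ir(cod)(PCy3)(py)]PF6 (10 mol%), H2 (4 bar), CH2Cl2, rt
Reagents that add atoms: none
Why: hydroxyl-directed homogeneous hydrogenation: the pseudoaxial homoallylic C1–OH binds the cationic iridium centre (as in cyclohex-3-enols of the terpinen-4-ol type) and both hydrogens are delivered syn to the face that carries the OH, which sets C3 (R) and C4 (R) with methyl and aryl cis to each other and trans to the C2 methyl group.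

**Step 10**
Reactants: 13 (1S,2S,3R,4R)-4-[3-(benzyloxy)-4-methoxyphenyl]-6,7-dimethoxy-2,3-dimethyl-1,2,3,4-tetrahydronaphthalen-1-ol
Product: 14 (2S,3R,4R)-4-[3-(benzyloxy)-4-methoxyphenyl]-6,7-dimethoxy-2,3-dimethyl-3,4-dihydronaphthalen-1(2H)-one
Conditions: Dess–Martin periodinane, CH2Cl2, 0 °C to rt
Reagents that add atoms: none
Why: Dess–Martin oxidation of the secondary benzylic alcohol under near-neutral conditions removes the relay stereocentre at C1 and leaves C2 in the configuration that is also the thermodynamic one.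

**Step 11**
Reactants: 14 (2S,3R,4R)-4-[3-(benzyloxy)-4-methoxyphenyl]-6,7-dimethoxy-2,3-dimethyl-3,4-dihydronaphthalen-1(2H)-one
Product: 15 (2S,3R,4R)-4-(3-hydroxy-4-methoxyphenyl)-6,7-dimethoxy-2,3-dimethyl-3,4-dihydronaphthalen-1(2H)-one
Conditions: H2 (1 bar), 10% Pd/C, EtOAc, rt
Reagents that add atoms: none
Why: hydrogenolysis of the benzyl ether under neutral conditions should free the phenol without reducing the hindered electron-rich aryl ketone or disturbing C2.

**Compound list**

1 | 5-bromo-2-methoxyphenol | COc1ccc(Br)cc1O | starting material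
2 | 2-(benzyloxy)-4-bromo-1-methoxybenzene | COc1ccc(Br)cc1OCc1ccccc1 | intermediate
3 | (R)-but-3-yn-2-ol | C[C@H](C#C)O | starting material
4 | (R)-but-3-yn-2-yl methanesulfonate | C[C@H](C#C)OS(C)(=O)=O | intermediate
5 | 3,4-dimethoxybenzaldehyde (veratraldehyde) | COc1ccc(C=O)cc1OC | starting material
6 | (Sa)-buta-1,2-dien-1-ylindium iodide methanesulfonate (allenylindium reagent, not isolated) | [H]C(C)=[C@]=C([H])[In](I)OS(C)(=O)=O | intermediate
7 | (1S,2S)-1-(3,4-dimethoxyphenyl)-2-methylbut-3-yn-1-ol | COc1ccc([C@@H](O)[C@@H](C)C#C)cc1OC | intermediate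
8 | [(1S,2S)-1-(3,4-dimethoxyphenyl)-2-methylbut-3-yn-1-yl]oxy-triisopropylsilane | COc1ccc([C@@H](O[Si](C(C)C)(C(C)C)C(C)C)[C@@H](C)C#C)cc1OC | intermediate
9 | (3S,4S)-1-[3-(benzyloxy)-4-methoxyphenyl]-4-(3,4-dimethoxyphenyl)-3-methyl-4-(triisopropylsilyloxy)but-1-yne | COc1ccc([C@@H](O[Si](C(C)C)(C(C)C)C(C)C)[C@@H](C)C#Cc2ccc(OC)c(OCc3ccccc3)c2)cc1OC | intermediate
10 | (1S,2R)-4-[3-(benzyloxy)-4-methoxyphenyl]-3-iodo-6,7-dimethoxy-2-methyl-1-(triisopropylsilyloxy)-1,2-dihydronaphthalene | COc1cc2c(cc1OC)[C@@H](O[Si](C(C)C)(C(C)C)C(C)C)[C@@H](C)C(I)=C2c1ccc(OC)c(OCc3ccccc3)c1 | intermediate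
11 | (1S,2S)-4-[3-(benzyloxy)-4-methoxyphenyl]-6,7-dimethoxy-2,3-dimethyl-1-(triisopropylsilyloxy)-1,2-dihydronaphthalene | COc1cc2c(cc1OC)[C@@H](O[Si](C(C)C)(C(C)C)C(C)C)[C@@H](C)C(C)=C2c1ccc(OC)c(OCc3ccccc3)c1 | intermediate
12 | (1S,2S)-4-[3-(benzyloxy)-4-methoxyphenyl]-6,7-dimethoxy-2,3-dimethyl-1,2-dihydronaphthalen-1-ol | COc1cc2c(cc1OC)[C@@H](O)[C@@H](C)C(C)=C2c1ccc(OC)c(OCc3ccccc3)c1 | intermediate
13 | (1S,2S,3R,4R)-4-[3-(benzyloxy)-4-methoxyphenyl]-6,7-dimethoxy-2,3-dimethyl-1,2,3,4-tetrahydronaphthalen-1-ol | COc1cc2c(cc1OC)[C@@H](O)[C@@H](C)[C@H](C)[C@@H]2c1ccc(OC)c(OCc3ccccc3)c1 | intermediate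
14 | (2S,3R,4R)-4-[3-(benzyloxy)-4-methoxyphenyl]-6,7-dimethoxy-2,3-dimethyl-3,4-dihydronaphthalen-1(2H)-one | COc1cc2c(cc1OC)C(=O)[C@@H](C)[C@H](C)[C@@H]2c1ccc(OC)c(OCc3ccccc3)c1 | intermediate
15 | (2S,3R,4R)-4-(3-hydroxy-4-methoxyphenyl)-6,7-dimethoxy-2,3-dimethyl-3,4-dihydronaphthalen-1(2H)-one | COc1cc2c(cc1OC)C(=O)[C@@H](C)[C@H](C)[C@@H]2c1ccc(OC)c(O)c1 | target

**Step count and risks**

Total step count: 11. Longest linear sequence: 10 steps (3 to 15 through steps 2 to 11); step 1 is a one-step side branch.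

Step 6 (key step). What may go wrong: capture of the iodirenium ion by the C1 oxygen (5-endo closure with loss of the silyl group), or iodination and ipso attack on ring A in place of closure at C4a. Fallback (sets out from 9, comes back at 11): the trigger is changed from a stoichiometric halonium ion to a catalytic π-acid, for which O-attack is reversible and only the C–C closure is productive. Ph3PAuNTf2 (5 mol%, CH2Cl2, rt) should give, by 6-endo-dig hydroarylation, (1S,2S)-4-[3-(benzyloxy)-4-methoxyphenyl]-6,7-dimethoxy-2-methyl-1-(triisopropylsilyloxy)-1,2-dihydronaphthalene F1. Pyridinium tribromide with pyridine (CH2Cl2, 0 °C), the known bromination–dehydrobromination of 1-aryl-3,4-dihydronaphthalenes, should then give the (1S,2R)-3-bromo-1,2-dihydronaphthalene F2, and the Negishi conditions of step 7 convert F2 into 11.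

Step 9. What may go wrong: hydrogen delivery without coordination to the hydroxyl group (to the less hindered face, away from OH and the C2 methyl), or acid-triggered loss of water from the arene hydrate under the iridium hydride. Fallback (sets out from 5, comes back at 15): direction by the hydroxyl group is given up for steric control, which needs the mirror-image relay at C1 and C2. (S)-But-3-yn-2-ol (C[C@@H](C#C)O, bought) is taken through the chemistry of steps 2 to 7 with 5 and 2. This gives in turn (S)-but-3-yn-2-yl methanesulfonate F3, the (Ra)-allenylindium reagent F4, (1R,2R)-1-(3,4-dimethoxyphenyl)-2-methylbut-3-yn-1-ol F5, the (1R,2R)-TIPS ether F6, the (3R,4R)-arene–yne F7, the (1R,2S)-3-iodo-1,2-dihydronaphthalene F8 and the (1R,2R)-2,3-dimethyl-1,2-dihydronaphthalene silyl ether F9. In F9 the silyloxy group and the C2 methyl group block the same face, so heterogeneous hydrogenation (H2 5 bar, 10% Pd/C, EtOAc) should add from the open face and also remove the benzyl group, giving the all-cis (1R,2R,3R,4R)-tetralin silyl ether phenol F10. TBAF gives the (1R,2R,3R,4R)-tetralol phenol F11, MnO2 (CH2Cl2) oxidises the benzylic alcohol to the all-cis (2R,3R,4R)-ketone F12, and K2CO3 in MeOH epimerises C2 to the more stable 2,3-trans isomer 15.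

Step 3. What may go wrong: eroded anti/syn selectivity or partial racemisation of the allenylindium reagent in the addition to an aromatic aldehyde. Fallback (sets out from 5, comes back at 8): Brown (E)-crotylboration of 5 with the antipode of (E)-crotyl-B(Ipc)2 that adds to the Si face of the aldehyde (THF, -78 °C; NaOH, H2O2) should give (1S,2S)-1-(3,4-dimethoxyphenyl)-2-methylbut-3-en-1-ol F13. TIPSOTf and 2,6-lutidine give the (1S,2S)-TIPS ether F14. Ozonolysis (O3, CH2Cl2/MeOH, -78 °C; Me2S) gives (2R,3S)-3-(3,4-dimethoxyphenyl)-2-methyl-3-(triisopropylsilyloxy)propanal F15, and Ohira–Bestmann homologation (dimethyl (1-diazo-2-oxopropyl)phosphonate, K2CO3, MeOH, 0 °C) converts F15 into 8.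

**Further compounds**

F1 | step 6 | (1S,2S)-4-[3-(benzyloxy)-4-methoxyphenyl]-6,7-dimethoxy-2-methyl-1-(triisopropylsilyloxy)-1,2-dihydronaphthalene | COc1cc2c(cc1OC)[C@@H](O[Si](C(C)C)(C(C)C)C(C)C)[C@@H](C)C=C2c1ccc(OC)c(OCc3ccccc3)c1
F2 | step 6 | (1S,2R)-4-[3-(benzyloxy)-4-methoxyphenyl]-3-bromo-6,7-dimethoxy-2-methyl-1-(triisopropylsilyloxy)-1,2-dihydronaphthalene | COc1cc2c(cc1OC)[C@@H](O[Si](C(C)C)(C(C)C)C(C)C)[C@@H](C)C(Br)=C2c1ccc(OC)c(OCc3ccccc3)c1
F3 | step 9 | (S)-but-3-yn-2-yl methanesulfonate | C[C@@H](C#C)OS(C)(=O)=O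
F4 | step 9 | (Ra)-buta-1,2-dien-1-ylindium iodide methanesulfonate | [H]C(C)=[C@@]=C([H])[In](I)OS(C)(=O)=O
F5 | step 9 | (1R,2R)-1-(3,4-dimethoxyphenyl)-2-methylbut-3-yn-1-ol | COc1ccc([C@H](O)[C@H](C)C#C)cc1OC
F6 | step 9 | [(1R,2R)-1-(3,4-dimethoxyphenyl)-2-methylbut-3-yn-1-yl]oxy-triisopropylsilane | COc1ccc([C@H](O[Si](C(C)C)(C(C)C)C(C)C)[C@H](C)C#C)cc1OC
F7 | step 9 | (3R,4R)-1-[3-(benzyloxy)-4-methoxyphenyl]-4-(3,4-dimethoxyphenyl)-3-methyl-4-(triisopropylsilyloxy)but-1-yne | COc1ccc([C@H](O[Si](C(C)C)(C(C)C)C(C)C)[C@H](C)C#Cc2ccc(OC)c(OCc3ccccc3)c2)cc1OC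
F8 | step 9 | (1R,2S)-4-[3-(benzyloxy)-4-methoxyphenyl]-3-iodo-6,7-dimethoxy-2-methyl-1-(triisopropylsilyloxy)-1,2-dihydronaphthalene | COc1cc2c(cc1OC)[C@H](O[Si](C(C)C)(C(C)C)C(C)C)[C@H](C)C(I)=C2c1ccc(OC)c(OCc3ccccc3)c1
F9 | step 9 | (1R,2R)-4-[3-(benzyloxy)-4-methoxyphenyl]-6,7-dimethoxy-2,3-dimethyl-1-(triisopropylsilyloxy)-1,2-dihydronaphthalene | COc1cc2c(cc1OC)[C@H](O[Si](C(C)C)(C(C)C)C(C)C)[C@H](C)C(C)=C2c1ccc(OC)c(OCc3ccccc3)c1
F10 | step 9 | (1R,2R,3R,4R)-4-(3-hydroxy-4-methoxyphenyl)-6,7-dimethoxy-2,3-dimethyl-1-(triisopropylsilyloxy)-1,2,3,4-tetrahydronaphthalene | COc1cc2c(cc1OC)[C@H](O[Si](C(C)C)(C(C)C)C(C)C)[C@H](C)[C@H](C)[C@@H]2c1ccc(OC)c(O)c1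
F11 | step 9 | (1R,2R,3R,4R)-4-(3-hydroxy-4-methoxyphenyl)-6,7-dimethoxy-2,3-dimethyl-1,2,3,4-tetrahydronaphthalen-1-ol | COc1cc2c(cc1OC)[C@H](O)[C@H](C)[C@H](C)[C@@H]2c1ccc(OC)c(O)c1
F12 | step 9 | (2R,3R,4R)-4-(3-hydroxy-4-methoxyphenyl)-6,7-dimethoxy-2,3-dimethyl-3,4-dihydronaphthalen-1(2H)-one | COc1cc2c(cc1OC)C(=O)[C@H](C)[C@H](C)[C@@H]2c1ccc(OC)c(O)c1
F13 | step 3 | (1S,2S)-1-(3,4-dimethoxyphenyl)-2-methylbut-3-en-1-ol | COc1ccc([C@@H](O)[C@@H](C)C=C)cc1OC
F14 | step 3 | [(1S,2S)-1-(3,4-dimethoxyphenyl)-2-methylbut-3-en-1-yl]oxy-triisopropylsilane | COc1ccc([C@@H](O[Si](C(C)C)(C(C)C)C(C)C)[C@@H](C)C=C)cc1OC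
F15 | step 3 | (2R,3S)-3-(3,4-dimethoxyphenyl)-2-methyl-3-(triisopropylsilyloxy)propanal | COc1ccc([C@@H](O[Si](C(C)C)(C(C)C)C(C)C)[C@@H](C)C=O)cc1OC
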